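I decided to count one thing, how many times the exchange between Qe and Ze can halve its distance from balance within the run, and to let every other time in the flask be measured against that.

    Ja + Wu → Qe (k1 = 1.5 /M/min)
    Qe ⇌ Ze (K2 = 0.86, k2 = 0.074 /min)
    Ty ⇌ Ja, rate k3*(cs3 - [Ja]) while solid is left; crystals form when [Ja] > cs3 (cs3 = 0.058 M, k3 = 0.061 /min)

| setting | ash | cedar | elm |
|---|---|---|---|
| Ty | 0.060 M | 0.10 M | 0.15 M |
| Wu | 1.00 equiv | 1.00 equiv | 1.00 equiv |
| time | 2.5 h | 2.5 h | 2.5 h |

- as a solid, counted per litre of solution: Ty
- at the start none of Ty is in solution
- "hardly changes" means that all values lie within two and a half points (for a concentration: within two and a half percent of the largest)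
- run time (ash): 2.5 h

1. share of Qe in all that became Qe or Ze for ash, cedar, elm, in this order
2. the course of these numbers from the first flask to the last (rises all the way / falls, then rises / hardly changes / rises, then falls / falls all the way)

Qe and Ze relax towards balance at the sum of the forward and backward rate constants, which gave me a relaxation half-life of 0.0722 h, the fastest rung of my ladder. The next rung was Ja, whose half-life against Wu as charged in ash is 0.13 h, longer than the exchange half-life, so I expected Qe to be shared out with Ze almost as it was made. Slower still in ash was the solid: reckoned at its full speed of dissolving, with no Ja in solution, the charge of Ty takes 0.283 h to enter solution in ash and 0.707 h in elm, a lower estimate that in elm is still shorter than the run. On the last rung, with Wu charged at 1.00 equiv to Ty, I expected Ja and Wu to thin out together in a second-order tail that goes on feeding Qe slowly, with Qe and Ze held close to their balance.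

Dividing the run by the relaxation half-life gave my carried quantity, the relaxation count, which came to 34.6. Its expression holds no concentration, so the count is the same for ash, cedar and elm, and the exchange half-life is far shorter than the run. This is thermodynamic control, and I committed to the balance share of Qe, 53.8%, in each flask, a course that hardly changes.

The forecast gave 53.9%, 53.9% and 53.9%, course hardly changes, against my 53.8%, allowing for a tail worth “only one or two tenths of a point”.

The flasks gave 53.9%, 53.9% and 53.9%, course hardly changes. The 34.6 relaxation half-lives of ash work through the way back: the falling back of Ze to Qe is the main reason for the share, for ash stands at 53.9% with that step and at 0.948% in the same run with that step taken away. Elm, charged with Ty at 0.15 M and carrying the same count of 34.6, behaves alike, with 53.9% with the way back and 0.734% in the same run with the way back taken away.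

The rate constants were set for the occasion.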